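**Plan**

- Retrosynthetic cuts, in order: C1'–C2' of ring D (aldol); the C2'=C3' enone olefin of the side chain (cross-metathesis); the C7–C7' biaryl bond (Suzuki–Miyaura); the C4a'–C4' aryl–allyl bond (Stille); C1–C2 and C3–C4 of ring A (Michael–Dieckmann annulation).
- Forward: ring A is annulated onto a brominated toluate made from 2-bromo-5-methylphenol, giving the naphthalene (rings A/B) as its C7 boronate. Ring C comes from 2-bromo-5-iodophenol and receives a methallyl group at C4a'. The two arenes are then joined, the methallyl group is turned into the enone, the phenols are freed, and ring D is closed last.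
- Enabling feature: C1'(OH)–C2'(H)(acetyl) is an anti aldol unit inside ring D. C2' is α to the ketone and the inner end of a dienol C2'–C3'=C4' conjugated to ring C, and the aldehyde carbon C1' sits ortho to that chain on ring C.
- Stereochemistry: C1' and C2' are both set in the last step by D-proline (carboxylic-acid-directed enamine aldol, anti); no later step can erode them.

Key step: step 12

Locants: naphthalene half C1–C8a (ring A = C1–C4, C4a, C8a with 1-OH, 2-acetyl, 3-methyl; ring B = C5–C8 with the biaryl carbon C7 and 8-OH); dihydronaphthalene half primed (ring C aromatic, ring D = C1'–C4').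

Remark: the C7–C7' axis has only two ortho substituents (both OH) and is taken to rotate freely, so C1' and C2' are the only stereo-elements; the E enone drawn for 16 and 17 is the expected major geometry, and any Z isomer would enter step 12 through the same dienamine.

**Route**

Step 1
Reactants: 1 2-bromo-5-methylphenol
Product: 2 3-bromo-2-hydroxy-6-methylbenzaldehyde
Conditions: MgCl2, Et3N, (CH2O)n, MeCN, reflux; dilute aq HCl work-up
Reagents that add atoms: paraformaldehyde (as formaldehyde), C=O
Why: Casnati–Skattebøl ortho-formylation passes formaldehyde from the magnesium phenoxide only to a carbon ortho to oxygen, and C6 is the one free ortho position of 1.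

Step 2
Reactants: 2 3-bromo-2-hydroxy-6-methylbenzaldehyde
Product: 3 3-bromo-2-(methoxymethoxy)-6-methylbenzaldehyde
Conditions: MOMCl, i-Pr2NEt, CH2Cl2, 0 °C to rt
Reagents that add atoms: chloromethyl methyl ether, COCCl
Why: O-alkylation of the phenol (Williamson-type) gives an acetal ether that should withstand amide bases, iodine/KOH and the palladium steps and still leave under mild acid.

Step 3
Reactants: 3 3-bromo-2-(methoxymethoxy)-6-methylbenzaldehyde
Product: 4 methyl 3-bromo-2-(methoxymethoxy)-6-methylbenzoate
Conditions: I2, KOH, MeOH, 0 °C to rt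
Reagents that add atoms: methanol, CO
Why: Oxidative esterification of a non-enolisable aryl aldehyde through its methanol hemiacetal runs in basic methanol, where the MOM ether and the aryl bromide are inert.

Step 4
Reactants: 4 methyl 3-bromo-2-(methoxymethoxy)-6-methylbenzoate; 5 (E)-4-methoxypent-3-en-2-one
Product: 7 1-[7-bromo-1-hydroxy-8-(methoxymethoxy)-3-methylnaphthalen-2-yl]ethan-1-one, via Michael–Dieckmann adduct 6 (not isolated)
Conditions: LiN(i-Pr)2 (2.2 equiv), THF, −78 °C; then 5, −78 °C to rt; aq NH4Cl
Reagents that add atoms: none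
Why: In this tandem Michael–Dieckmann (Staunton–Weinreb-type) annulation the laterally lithiated toluate adds to C4 of the β-methoxy enone, the enolate closes onto the ester to give 6, and loss of methanol aromatises ring A to the chelated 2-acetyl-1-naphthol; benzylic deprotonation at −78 °C should be far faster than any attack of the amide base on the aryl bromide.

Step 5
Reactants: 7 1-[7-bromo-1-hydroxy-8-(methoxymethoxy)-3-methylnaphthalen-2-yl]ethan-1-one
Product: 8 1-[1-hydroxy-8-(methoxymethoxy)-3-methyl-7-(4,4,5,5-tetramethyl-1,3,2-dioxaborolan-2-yl)naphthalen-2-yl]ethan-1-one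
Conditions: B2pin2, Pd(dppf)Cl2 (5 mol%), KOAc, 1,4-dioxane, 90 °C
Reagents that add atoms: bis(pinacolato)diboron, CC1(C)OB(OC1(C)C)B1OC(C)(C)C(C)(C)O1
Why: Miyaura borylation of an aryl bromide with the weak base KOAc tolerates the hydrogen-bonded naphthol, the aryl ketone and the MOM ether.

Step 6
Reactants: 9 2-bromo-5-iodophenol
Product: 10 3-bromo-2-hydroxy-6-iodobenzaldehyde
Conditions: MgCl2, Et3N, (CH2O)n, MeCN, reflux; dilute aq HCl work-up
Reagents that add atoms: paraformaldehyde (as formaldehyde), C=O
Why: The same Casnati–Skattebøl ortho-formylation can only reach C6 of 9, which places bromine ortho to the hydroxyl (future biaryl carbon C7') and iodine ortho to the formyl group (future C4a').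

Step 7
Reactants: 10 3-bromo-2-hydroxy-6-iodobenzaldehyde
Product: 11 3-bromo-6-iodo-2-(methoxymethoxy)benzaldehyde
Conditions: MOMCl, i-Pr2NEt, CH2Cl2, 0 °C to rt
Reagents that add atoms: chloromethyl methyl ether, COCCl
Why: O-alkylation as in step 2 removes the acidic, aldehyde-activating phenol before the two cross-couplings.

Step 8
Reactants: 11 3-bromo-6-iodo-2-(methoxymethoxy)benzaldehyde; 12 tributyl(2-methylprop-2-enyl)stannane
Product: 13 3-bromo-2-(methoxymethoxy)-6-(2-methylprop-2-enyl)benzaldehyde
Conditions: Pd(PPh3)4 (5 mol%), toluene, 80 °C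
Reagents that add atoms: none
Why: Stille allyl–aryl coupling needs no base and so spares the aldehyde, zerovalent palladium inserts into the C–I bond ortho to the formyl group well before the C–Br bond, and the symmetric methallyl unit raises no α/γ question.

Step 9
Reactants: 8 1-[1-hydroxy-8-(methoxymethoxy)-3-methyl-7-(4,4,5,5-tetramethyl-1,3,2-dioxaborolan-2-yl)naphthalen-2-yl]ethan-1-one; 13 3-bromo-2-(methoxymethoxy)-6-(2-methylprop-2-enyl)benzaldehyde
Product: 14 3-[7-acetyl-8-hydroxy-1-(methoxymethoxy)-6-methylnaphthalen-2-yl]-2-(methoxymethoxy)-6-(2-methylprop-2-enyl)benzaldehyde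
Conditions: Pd(OAc)2 (5 mol%), SPhos (10 mol%), K3PO4, toluene/H2O, 80 °C
Reagents that add atoms: none
Why: Suzuki–Miyaura coupling with a biarylphosphine ligand joins two arenes that each carry a single ortho alkoxy group, and aqueous phosphate is too weak to touch the non-enolisable aldehyde, the hindered aryl ketone or the isolated alkene.

Step 10
Reactants: 14 3-[7-acetyl-8-hydroxy-1-(methoxymethoxy)-6-methylnaphthalen-2-yl]-2-(methoxymethoxy)-6-(2-methylprop-2-enyl)benzaldehyde; 15 but-3-en-2-one
Product: 16 3-[7-acetyl-8-hydroxy-1-(methoxymethoxy)-6-methylnaphthalen-2-yl]-2-(methoxymethoxy)-6-[(E)-2-methyl-4-oxopent-2-enyl]benzaldehyde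
Conditions: 15 (10 equiv), second-generation Hoveyda–Grubbs catalyst (H2IMes)Cl2Ru(=CH-C6H4-2-OiPr) (10 mol%), p-benzoquinone (10 mol%), CH2Cl2, 40 °C
Reagents that add atoms: none
Why: Olefin cross-metathesis of a 1,1-disubstituted alkene with excess enone is driven by loss of ethene, should favour the E trisubstituted enone, and runs under neutral conditions, so the enone first appears next to the aldehyde without any base that could close ring D early.

Step 11
Reactants: 16 3-[7-acetyl-8-hydroxy-1-(methoxymethoxy)-6-methylnaphthalen-2-yl]-2-(methoxymethoxy)-6-[(E)-2-methyl-4-oxopent-2-enyl]benzaldehyde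
Product: 17 3-(7-acetyl-1,8-dihydroxy-6-methylnaphthalen-2-yl)-2-hydroxy-6-[(E)-2-methyl-4-oxopent-2-enyl]benzaldehyde
Conditions: 3 M aq HCl, THF, 0 to 20 °C, short contact time; NaH2PO4/Na2HPO4 buffer (pH 7) work-up
Reagents that add atoms: none
Why: Acid hydrolysis of the two MOM acetals is assisted by the neighbouring formyl and peri-hydroxyl groups and should be complete at or below room temperature, before the enone can enolise toward C4'.

Step 12
Reactants: 17 3-(7-acetyl-1,8-dihydroxy-6-methylnaphthalen-2-yl)-2-hydroxy-6-[(E)-2-methyl-4-oxopent-2-enyl]benzaldehyde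
Product: 20 1-[(1S,2R)-7-(7-acetyl-1,8-dihydroxy-6-methylnaphthalen-2-yl)-1,8-dihydroxy-3-methyl-1,2-dihydronaphthalen-2-yl]ethan-1-one (CNP0298944.1), via D-proline dienamine 18 (not isolated), via aldol iminium carboxylate 19 (not isolated)
Conditions: D-proline (30 mol%), DMSO (0.05 M), 20 °C; then NaH2PO4/Na2HPO4 buffer (pH 7), EtOAc, 0 °C; chromatography on buffered silica at 0 °C
Reagents that add atoms: none
Why: Proposed new method: condensation of D-proline with the enone carbonyl of 17 gives an iminium ion that sheds a benzylic C4' proton to form dienamine 18, which attacks the neighbouring formyl carbon C1' through its inner carbon C2' to give iminium carboxylate 19, and hydrolysis of 19 releases 20 and the catalyst. The closest known reaction type is the proline-catalysed 6-enolexo intramolecular aldol reaction of saturated keto aldehydes and dialdehydes (Hajos–Parrish-type enamine aldolisation), extended here to an enone donor that reacts at its α-carbon as in dienamine catalysis. Ring D closes in the 6-(enolexo)-exo-trig mode; bonding from C4' would have to make a benzocyclobutene and bonding from the acetyl methyl an eight-membered ring, so ring size secures the α-regiochemistry, while the non-enolisable aryl aldehyde can only be the acceptor and the chelated naphthyl ketone stays out. C2' is fixed by the carboxylic acid of the catalyst, which hydrogen-bonds the aldehyde oxygen and brings it to the enamine face on its own side; C1' follows from the chair-like enamine–acid transition state, in which ring C lies gauche to the enamine α-substituent C3', which is just the geometry the C4a'–C4' tether imposes, so the anti (trans) aldol is expected, and since L-proline gives (S)-α,(R)-carbinol anti aldols with aryl aldehydes, D-proline should give (1'S,2'R). The step also needs the dienamine isomer with ring C and C2' on the same side of C3'=C4', which is replenished from the other isomer through the iminium ion, and it needs the product to escape dehydration to the naphthalene, for which the near-neutral catalyst, 20 °C, high dilution and a cold buffered work-up are chosen.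

**Compound list**

1 | 2-bromo-5-methylphenol | Cc1ccc(Br)c(O)c1 | starting material
2 | 3-bromo-2-hydroxy-6-methylbenzaldehyde | Cc1ccc(Br)c(O)c1C=O | intermediate
3 | 3-bromo-2-(methoxymethoxy)-6-methylbenzaldehyde | COCOc1c(Br)ccc(C)c1C=O | intermediate
4 | methyl 3-bromo-2-(methoxymethoxy)-6-methylbenzoate | COCOc1c(Br)ccc(C)c1C(=O)OC | intermediate
5 | (E)-4-methoxypent-3-en-2-one | CO/C(C)=C/C(C)=O | starting material
6 | 2-acetyl-7-bromo-3-methoxy-8-(methoxymethoxy)-3-methyl-3,4-dihydronaphthalen-1(2H)-one (Michael–Dieckmann adduct, present as its lithium enolate, diastereomer mixture, not isolated) | CC(=O)C1C(=O)c2c(OCOC)c(Br)ccc2CC1(C)OC | intermediate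
7 | 1-[7-bromo-1-hydroxy-8-(methoxymethoxy)-3-methylnaphthalen-2-yl]ethan-1-one | CC(=O)c1c(C)cc2ccc(Br)c(OCOC)c2c1O | intermediate
8 | 1-[1-hydroxy-8-(methoxymethoxy)-3-methyl-7-(4,4,5,5-tetramethyl-1,3,2-dioxaborolan-2-yl)naphthalen-2-yl]ethan-1-one | CC(=O)c1c(C)cc2ccc(B3OC(C)(C)C(C)(C)O3)c(OCOC)c2c1O | intermediate
9 | 2-bromo-5-iodophenol | Oc1cc(I)ccc1Br | starting material
10 | 3-bromo-2-hydroxy-6-iodobenzaldehyde | O=Cc1c(O)c(Br)ccc1I | intermediate
11 | 3-bromo-6-iodo-2-(methoxymethoxy)benzaldehyde | COCOc1c(Br)ccc(I)c1C=O | intermediate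
12 | tributyl(2-methylprop-2-enyl)stannane | C=C(C)C[Sn](CCCC)(CCCC)CCCC | starting material
13 | 3-bromo-2-(methoxymethoxy)-6-(2-methylprop-2-enyl)benzaldehyde | COCOc1c(Br)ccc(CC(C)=C)c1C=O | intermediate
14 | 3-[7-acetyl-8-hydroxy-1-(methoxymethoxy)-6-methylnaphthalen-2-yl]-2-(methoxymethoxy)-6-(2-methylprop-2-enyl)benzaldehyde | CC(=O)c1c(C)cc2ccc(-c3ccc(CC(C)=C)c(C=O)c3OCOC)c(OCOC)c2c1O | intermediate
15 | but-3-en-2-one (methyl vinyl ketone) | C=CC(C)=O | starting material
16 | 3-[7-acetyl-8-hydroxy-1-(methoxymethoxy)-6-methylnaphthalen-2-yl]-2-(methoxymethoxy)-6-[(E)-2-methyl-4-oxopent-2-enyl]benzaldehyde | CC(=O)c1c(C)cc2ccc(-c3ccc(C/C(C)=C/C(C)=O)c(C=O)c3OCOC)c(OCOC)c2c1O | intermediate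
17 | 3-(7-acetyl-1,8-dihydroxy-6-methylnaphthalen-2-yl)-2-hydroxy-6-[(E)-2-methyl-4-oxopent-2-enyl]benzaldehyde | CC(=O)c1c(C)cc2ccc(-c3ccc(C/C(C)=C/C(C)=O)c(C=O)c3O)c(O)c2c1O | intermediate
18 | D-proline dienamine of 17: (2R)-1-[(2E,4Z)-5-aryl-4-methylpenta-2,4-dien-2-yl]pyrrolidine-2-carboxylic acid, aryl = ring C of 17; nitrogen trans to C3', ring C cis to C2' across C3'=C4' (not isolated) | C/C(N1CCC[C@@H]1C(O)=O)=C\C(C)=C/c1ccc(-c2ccc3cc(C)c(C(C)=O)c(O)c3c2O)c(O)c1C=O | intermediate
19 | iminium carboxylate (zwitterion) formed from the C2' acetyl carbon of 20 and D-proline, C1' and C2' arranged in space as in 20 (not isolated) | CC(=O)c1c(C)cc2ccc(-c3ccc4c(c3O)[C@@H](O)[C@H](C(C)=[N+]5CCC[C@@H]5C([O-])=O)C(C)=C4)c(O)c2c1O | intermediate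
20 | 1-[(1S,2R)-7-(7-acetyl-1,8-dihydroxy-6-methylnaphthalen-2-yl)-1,8-dihydroxy-3-methyl-1,2-dihydronaphthalen-2-yl]ethan-1-one (CNP0298944.1) | CC(=O)c1c(C)cc2ccc(-c3ccc4c(c3O)[C@@H](O)[C@H](C(C)=O)C(C)=C4)c(O)c2c1O | target

**Step count and risks**

Total steps: 12. Longest linear sequence: 9 steps (steps 1–5, then 9–12, from 1); the ring C branch (steps 6–8) joins at step 9.

Steps most likely to fail:

1. Step 12 (proposed new method). The hindered conjugated ketone may condense with proline too slowly, facial or anti/syn control in the ring closure may be incomplete, and the aldol may lose water to the aromatic naphthalene while it forms. Fallback with known chemistry, from 17 back to 20: ring D is closed without enantiocontrol by the classical pyrrolidine/acetic acid enamine aldol (CH2Cl2, 0 °C), which should give the trans aldol as a racemate, that is 20 together with its (1'R,2'S) enantiomer F1. The two enantiomers are then separated by preparative HPLC on a polysaccharide chiral stationary phase with a neutral eluent, and the route is rejoined at 20.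

2. Step 10. Initiation at the 1,1-disubstituted alkene may be slow, and ruthenium hydrides from catalyst decay may shift the double bond into conjugation with ring C before metathesis occurs. Fallback, from 3 (with 5 and 8) back to 16: the side chain is built by carbanion chemistry instead. Aldehyde 3 is condensed with tert-butylamine to (E)-N-tert-butyl-1-[3-bromo-2-(methoxymethoxy)-6-methylphenyl]methanimine F2. Lateral lithiation with LiN(i-Pr)2 (THF, −78 °C) and addition to enone 5, then cold dilute aqueous HCl, which collapses the adduct with loss of methanol and hydrolyses the imine, should give 3-bromo-2-(methoxymethoxy)-6-[(E)-2-methyl-4-oxopent-2-enyl]benzaldehyde F3. Suzuki–Miyaura coupling of F3 with boronate 8 under fluoride activation (Pd(OAc)2, SPhos, CsF, THF, 40 °C), mild enough not to enolise the enone, returns to the route at 16.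

3. Step 11. Acid may enolise the enone toward C4' and set off a non-selective ring closure with aromatisation, and the formaldehyde released may be captured by the electron-rich naphthol. Fallback, from 7 and 10 back to 17: the phenols are freed before the acid-sensitive groups exist. Bromide 7 is deprotected (3 M aq HCl, THF) to 1-(7-bromo-1,8-dihydroxy-3-methylnaphthalen-2-yl)ethan-1-one F4, which is borylated (B2pin2, Pd(dppf)Cl2, KOAc, dioxane) to 1-[1,8-dihydroxy-3-methyl-7-(4,4,5,5-tetramethyl-1,3,2-dioxaborolan-2-yl)naphthalen-2-yl]ethan-1-one F5. Phenol 10 is coupled directly with stannane 12 (Pd(PPh3)4, toluene, 80 °C) to 3-bromo-2-hydroxy-6-(2-methylprop-2-enyl)benzaldehyde F6. Suzuki–Miyaura coupling of F5 with F6 (Pd(OAc)2, SPhos, K3PO4, toluene/H2O; unprotected 3-bromosalicylaldehydes are established partners) gives 3-(7-acetyl-1,8-dihydroxy-6-methylnaphthalen-2-yl)-2-hydroxy-6-(2-methylprop-2-enyl)benzaldehyde F7. Cross-metathesis of F7 with 15 under the conditions of step 10 returns to the route at 17.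

Further compounds
F1 | step 12 | 1-[(1R,2S)-7-(7-acetyl-1,8-dihydroxy-6-methylnaphthalen-2-yl)-1,8-dihydroxy-3-methyl-1,2-dihydronaphthalen-2-yl]ethan-1-one (enantiomer of 20) | CC(=O)c1c(C)cc2ccc(-c3ccc4c(c3O)[C@H](O)[C@@H](C(C)=O)C(C)=C4)c(O)c2c1O
F2 | step 10 | (E)-N-tert-butyl-1-[3-bromo-2-(methoxymethoxy)-6-methylphenyl]methanimine | COCOc1c(Br)ccc(C)c1/C=N/C(C)(C)C
F3 | step 10 | 3-bromo-2-(methoxymethoxy)-6-[(E)-2-methyl-4-oxopent-2-enyl]benzaldehyde | COCOc1c(Br)ccc(C/C(C)=C/C(C)=O)c1C=O
F4 | step 11 | 1-(7-bromo-1,8-dihydroxy-3-methylnaphthalen-2-yl)ethan-1-one | CC(=O)c1c(C)cc2ccc(Br)c(O)c2c1O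
F5 | step 11 | 1-[1,8-dihydroxy-3-methyl-7-(4,4,5,5-tetramethyl-1,3,2-dioxaborolan-2-yl)naphthalen-2-yl]ethan-1-one | CC(=O)c1c(C)cc2ccc(B3OC(C)(C)C(C)(C)O3)c(O)c2c1O
F6 | step 11 | 3-bromo-2-hydroxy-6-(2-methylprop-2-enyl)benzaldehyde | O=Cc1c(O)c(Br)ccc1CC(C)=C
F7 | step 11 | 3-(7-acetyl-1,8-dihydroxy-6-methylnaphthalen-2-yl)-2-hydroxy-6-(2-methylprop-2-enyl)benzaldehyde | CC(=O)c1c(C)cc2ccc(-c3ccc(CC(C)=C)c(C=O)c3O)c(O)c2c1O
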